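All runs were computed from invented constants, noise included.

1. I wanted to know when ring stands highest in the flask, and how high.

| flask | starting material | remark | time |
|---|---|---|---|
| maple | 0.0050 M | run made earlier |  |
| cedar | 0.0075 M | run made earlier |  |
| flask | 0.010 M |  | 5.0 min |

| run | time / min | ring / % | starting material / % |
|---|---|---|---|
| maple | 0.250 | 27 | 59 |
| maple | 0.500 | 39 | 41 |
| maple | 0.833 | 46 | 30 |
| maple | 1.50 | 47 | 24 |
| maple | 3.00 | 44 | 18 |
| maple | 5.00 | 36 | 19 |
| cedar | 0.250 | 26 | 56 |
| cedar | 0.500 | 37 | 39 |
| cedar | 0.833 | 43 | 26 |
| cedar | 1.50 | 46 | 23 |
| cedar | 3.00 | 34 | 21 |
| cedar | 5.00 | 31 | 17 |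

(each reading ± 2 percentage points)

- in percentages every species weighs as the starting material in it: one open dimer or side product counts as two
- on the list of suspects stand: starting material <-> ring; 2 starting material <-> open dimer; starting material + ring -> side product

- time up to 5.0 min at which ring stands highest
- the amount of ring, in percent of the starting material charged, at that time

2. Ring forms from starting material and, on the list of suspects, returns to it, both ways first order, so I looked at their proportion. From 1.50 min on, ring made 67.6% of c_ring + c_starting material in maple and 64.5% in cedar. Together that read 66.1%: the ring share, c_ring/(c_ring + c_starting material) once it has stopped climbing.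

3. At 0.833 min the share still read 60.5% in maple. While it climbs, ring can gain on a shrinking sum; once it stands, ring follows that sum down. So I expected the flask's peak between 0.833 min and 1.50 min.

4. At 0.833 min the sum read 76.0% in maple and 69.0% in cedar. The charges rise in equal steps, so a straight line gave 62.0% for the flask. Times the share, my own rough figure for the flask's peak was 41.0%.

5. The forecast said 1.2 min and 40%, a little under my figure, and gave as its ground: “the observed peaks of 47 and 46 suggest a gentler fall”.

6. The flask gave 37.6% at 1.02 min: the time lay inside my window, and the height lay below my figure. The forecast's height held within its margin; its time was late by a factor of 1.18.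

    starting material ⇌ ring (K = 1.90, k = 0.0270 s⁻¹)
    2 starting material ⇌ open dimer (K = 190 L mol⁻¹, k = 1.20 L mol⁻¹ s⁻¹)
    starting material + ring → side product (k = 1.10 L mol⁻¹ s⁻¹)

By their own step, both ways together, ring and starting material relaxed with a half-life of 0.280 min, short against 5.0 min: a pre-equilibrium. At 5.00 min the ring share times the flask's sum gave 27.6% against 27.1%; in the neighbour with 0.017 M it gave 21.7% against 21.0%. Removing either loss moved the highest ring less than removing the way back, which took the flask from 37.6% to 69.6%, a gain of 32 percentage points.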